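## Retrosynthetic overview

1. Ester C–O bond (last step): the target is split into the monocyclic diterpenol and linoleic acid.
2. C9–H from C9–SO2Tol: the CH2 next to the ring (C9) is carried as a tosyl-stabilised carbanion equivalent, a reversed-polarity one-carbon linchpin, and the sulfonyl group is removed reductively at the end.
3. Key disconnection, ring C1–C9: decarboxylative Claisen rearrangement of the ring allylic ester of the fully elaborated tosyl acid. The umpoled C9 is delivered suprafacially to the allylic ring terminus, so the carbinol centre (set by CBS reduction of the enone) becomes the (S) ring centre and the olefin lands in the 2,3-position.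
4. C8–C9: mild alkylation of the ring tosylacetate with 8-bromogeranyl acetate (from geranyl acetate by SeO2 oxidation, then PBr3). Both carbons joined to C9 (C8 and ring C1) are natural allylic electrophiles.
5. Rings: no ring is formed. The cyclohexene is bought as 2,4,4-trimethylcyclohex-2-en-1-one and only refunctionalised.

Assumption: 2,4,4-trimethylcyclohex-2-en-1-one is taken as a catalogue compound. Side-chain carbons are numbered C1 (CH2O) to C9 (CH2 on the ring), and the ring carbon bearing the chain is ring C1.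

## Route

Step 1
Reactants: 1 2,4,4-trimethylcyclohex-2-en-1-one
Product: 2 (1R)-2,4,4-trimethylcyclohex-2-en-1-ol
Conditions: (S)-2-methyl-CBS-oxazaborolidine (C18H20BNO, 10 mol%), BH3·SMe2 (0.7 equiv), THF, −20 °C; MeOH quench
Reagents that add atoms: none
Why: Corey–Bakshi–Shibata reduction, in which the oxazaborolidine–BH3 complex binds the carbonyl anti to the larger α-methylvinyl arm and delivers hydride 1,2 to one face only, giving the (R)-carbinol in the same sense as acetophenone gives (R)-1-phenylethanol; this is the configuration that the later suprafacial rearrangement turns into the (S) ring centre.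

Step 2
Reactants: 2 (1R)-2,4,4-trimethylcyclohex-2-en-1-ol; 3 2-[(4-methylphenyl)sulfonyl]acetic acid
Product: 4 (1R)-2,4,4-trimethylcyclohex-2-en-1-yl 2-[(4-methylphenyl)sulfonyl]acetate
Conditions: DCC (1.1 equiv), 4-(dimethylamino)pyridine (5 mol%), CH2Cl2, 0 °C to rt
Reagents that add atoms: none
Why: Carbodiimide (Steglich-type) esterification, which for arylsulfonylacetic acids runs through the sulfonylketene and therefore acylates even this hindered secondary allylic alcohol at oxygen, with retention of the carbinol configuration.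

Step 3
Reactants: 5 geranyl acetate
Product: 6 (2E,6E)-8-hydroxy-3,7-dimethylocta-2,6-dien-1-yl acetate
Conditions: SeO2 (0.2 equiv), t-BuOOH (3 equiv), salicylic acid (0.1 equiv), CH2Cl2, rt, 24 h
Reagents that add atoms: tert-butyl hydroperoxide CC(C)(C)OO (terminal oxidant); selenium dioxide O=[Se]=O (catalytic oxygen carrier)
Why: Sharpless–Umbreit allylic hydroxylation (ene reaction, then [2,3]-shift of the allylseleninic acid) attacks the electron-rich terminal trisubstituted olefin at its (E)-methyl group, the 2,3-olefin being deactivated by the allylic acetate; no stereocentre is formed.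

Step 4
Reactants: 6 (2E,6E)-8-hydroxy-3,7-dimethylocta-2,6-dien-1-yl acetate
Product: 7 (2E,6E)-8-bromo-3,7-dimethylocta-2,6-dien-1-yl acetate
Conditions: PBr3 (0.4 equiv), Et2O, −10 to 0 °C
Reagents that add atoms: phosphorus tribromide BrP(Br)Br
Why: SN2 displacement of the bromophosphite ester of a primary allylic alcohol by bromide, which at low temperature proceeds without allylic transposition and keeps the E-geometry.

Step 5
Reactants: 4 (1R)-2,4,4-trimethylcyclohex-2-en-1-yl 2-[(4-methylphenyl)sulfonyl]acetate; 7 (2E,6E)-8-bromo-3,7-dimethylocta-2,6-dien-1-yl acetate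
Product: 8 (1R)-2,4,4-trimethylcyclohex-2-en-1-yl (4E,8E)-10-acetoxy-4,8-dimethyl-2-[(4-methylphenyl)sulfonyl]deca-4,8-dienoate
Conditions: K2CO3 (1.5 equiv), DMF, 0 °C to rt (4 in slight excess)
Reagents that add atoms: none
Why: Alkylation of an active methylene compound (pKa about 12), in which the carbonate-generated sulfonyl ester carbanion displaces the primary allylic bromide by SN2 with retention of the E-olefin under conditions mild enough for both esters; the new centre at the tosyl-bearing carbon forms as an epimer mixture that is erased later.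

Step 6
Reactants: 8 (1R)-2,4,4-trimethylcyclohex-2-en-1-yl (4E,8E)-10-acetoxy-4,8-dimethyl-2-[(4-methylphenyl)sulfonyl]deca-4,8-dienoate
Product: 11 (2E,6E)-3,7-dimethyl-9-[(4-methylphenyl)sulfonyl]-9-[(1S)-2,6,6-trimethylcyclohex-2-en-1-yl]nona-2,6-dien-1-yl acetate, via silyl ketene acetal 9 (not isolated), via trimethylsilyl ester 10 (not isolated)
Conditions: N,O-bis(trimethylsilyl)acetamide (0.3 equiv), KOAc (CH3CO2K, 0.1 equiv), toluene, 110 °C (microwave 150 °C if sluggish)
Reagents that add atoms: none
Why: Decarboxylative Claisen rearrangement (Ireland–Claisen [3,3] shift of silyl ketene acetal 9, then acetate-triggered desilylation and loss of CO2 from 10), in which the ring-enforced boat transition state forms the ring C1–C9 bond on the face from which the C–O bond leaves, so the (1R)-carbinol is transferred completely into the (1S) ring carbon with the double bond moved to C2=C3; the tosyl-bearing C9 thus acts as a reversed-polarity alkyl (CH2 dianion) synthon that joins C8 and ring C1, two carbons that are both natural allylic electrophiles.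

Step 7
Reactants: 11 (2E,6E)-3,7-dimethyl-9-[(4-methylphenyl)sulfonyl]-9-[(1S)-2,6,6-trimethylcyclohex-2-en-1-yl]nona-2,6-dien-1-yl acetate
Product: 13 (2E,6E)-3,7-dimethyl-9-[(1S)-2,6,6-trimethylcyclohex-2-en-1-yl]nona-2,6-dien-1-ol, via desulfonylated acetate 12 (not isolated)
Conditions: Na(Hg) (6% Na, 6 equiv Na), Na2HPO4, MeOH–THF, −20 to 0 °C; then K2CO3 (cat.), MeOH, rt
Reagents that add atoms: none
Why: Reductive desulfonylation by electron transfer from buffered sodium amalgam cleaves the C–SO2Ar bond to a carbanion that methanol protonates, leaving the isolated trisubstituted olefins and the ring stereocentre untouched, and carbonate-catalysed transesterification with methanol then removes the acetate.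

Step 8
Reactants: 13 (2E,6E)-3,7-dimethyl-9-[(1S)-2,6,6-trimethylcyclohex-2-en-1-yl]nona-2,6-dien-1-ol; 14 linoleic acid
Product: 15 (2E,6E)-3,7-dimethyl-9-[(1S)-2,6,6-trimethylcyclohex-2-en-1-yl]nona-2,6-dien-1-yl (9Z,12Z)-octadeca-9,12-dienoate
Conditions: DCC (1.2 equiv), 4-(dimethylamino)pyridine (10 mol%), CH2Cl2, 0 °C to rt, argon, dark
Reagents that add atoms: none
Why: Steglich esterification (DCC/DMAP acyl transfer) under neutral conditions at room temperature, which touches neither the skipped (Z,Z)-diene of the acid nor the allylic C–O bond, the E-olefins or the stereocentre.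

## Compound list

1 | 2,4,4-trimethylcyclohex-2-en-1-one | CC1=CC(C)(C)CCC1=O | starting material
2 | (1R)-2,4,4-trimethylcyclohex-2-en-1-ol | O[C@H]1C(C)=CC(C)(C)CC1 | intermediate
3 | 2-[(4-methylphenyl)sulfonyl]acetic acid (tosylacetic acid) | Cc1ccc(cc1)S(=O)(=O)CC(=O)O | starting material
4 | (1R)-2,4,4-trimethylcyclohex-2-en-1-yl 2-[(4-methylphenyl)sulfonyl]acetate | Cc1ccc(cc1)S(=O)(=O)CC(=O)O[C@H]1C(C)=CC(C)(C)CC1 | intermediate
5 | geranyl acetate, (2E)-3,7-dimethylocta-2,6-dien-1-yl acetate | CC(C)=CCC/C(C)=C/COC(C)=O | starting material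
6 | (2E,6E)-8-hydroxy-3,7-dimethylocta-2,6-dien-1-yl acetate | CC(=O)OC/C=C(\C)CC/C=C(\C)CO | intermediate
7 | (2E,6E)-8-bromo-3,7-dimethylocta-2,6-dien-1-yl acetate | CC(=O)OC/C=C(\C)CC/C=C(\C)CBr | intermediate
8 | (1R)-2,4,4-trimethylcyclohex-2-en-1-yl (4E,8E)-10-acetoxy-4,8-dimethyl-2-[(4-methylphenyl)sulfonyl]deca-4,8-dienoate, about 1:1 epimers at C2 of the acid | CC(=O)OC/C=C(\C)CC/C=C(\C)CC(C(=O)O[C@H]1C(C)=CC(C)(C)CC1)S(=O)(=O)c1ccc(C)cc1 | intermediate
9 | O-trimethylsilyl O-[(1R)-2,4,4-trimethylcyclohex-2-en-1-yl] ketene acetal of 8 (ketene acetal geometry not defined) | CC(=O)OC/C=C(\C)CC/C=C(\C)CC(=C(O[Si](C)(C)C)O[C@H]1C(C)=CC(C)(C)CC1)S(=O)(=O)c1ccc(C)cc1 | intermediate (not isolated)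
10 | trimethylsilyl (4E,8E)-10-acetoxy-4,8-dimethyl-2-[(4-methylphenyl)sulfonyl]-2-[(1S)-2,6,6-trimethylcyclohex-2-en-1-yl]deca-4,8-dienoate (epimers at C2) | CC(=O)OC/C=C(\C)CC/C=C(\C)CC(C(=O)O[Si](C)(C)C)([C@@H]1C(C)=CCCC1(C)C)S(=O)(=O)c1ccc(C)cc1 | intermediate (not isolated)
11 | (2E,6E)-3,7-dimethyl-9-[(4-methylphenyl)sulfonyl]-9-[(1S)-2,6,6-trimethylcyclohex-2-en-1-yl]nona-2,6-dien-1-yl acetate, epimers at C9 | CC(=O)OC/C=C(\C)CC/C=C(\C)CC([C@@H]1C(C)=CCCC1(C)C)S(=O)(=O)c1ccc(C)cc1 | intermediate
12 | (2E,6E)-3,7-dimethyl-9-[(1S)-2,6,6-trimethylcyclohex-2-en-1-yl]nona-2,6-dien-1-yl acetate | CC(=O)OC/C=C(\C)CC/C=C(\C)CC[C@@H]1C(C)=CCCC1(C)C | intermediate (not isolated)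
13 | (2E,6E)-3,7-dimethyl-9-[(1S)-2,6,6-trimethylcyclohex-2-en-1-yl]nona-2,6-dien-1-ol | OC/C=C(\C)CC/C=C(\C)CC[C@@H]1C(C)=CCCC1(C)C | intermediate
14 | linoleic acid, (9Z,12Z)-octadeca-9,12-dienoic acid | CCCCC/C=C\C/C=C\CCCCCCCC(=O)O | starting material
15 | (2E,6E)-3,7-dimethyl-9-[(1S)-2,6,6-trimethylcyclohex-2-en-1-yl]nona-2,6-dien-1-yl (9Z,12Z)-octadeca-9,12-dienoate | CCCCC/C=C\C/C=C\CCCCCCCC(=O)OC/C=C(\C)CC/C=C(\C)CC[C@@H]1C(C)=CCCC1(C)C | target

## Step count and risk

Total steps: 8. Longest linear sequence: 6 (steps 1, 2, 5, 6, 7, 8 from enone 1; the branch from geranyl acetate, steps 3, 4, 5, 6, 7, 8, is equally long).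

Steps most likely to fail:

Step 6 (key rearrangement). The ketene acetal 9 is fully substituted and must bond to a ring carbon flanked by the gem-dimethyl carbon, so the [3,3] shift may be slow and elimination of the allylic ester may compete. The fallback sets out from 4 and comes back at 11, with the two C–C bonds made in the opposite order. Ester 4, which has no α-substituent, is heated with N,O-bis(trimethylsilyl)acetamide and KOAc in toluene. Through the silyl ketene acetal of 4 F1 and trimethylsilyl 2-[(4-methylphenyl)sulfonyl]-2-[(1S)-2,6,6-trimethylcyclohex-2-en-1-yl]acetate F2 it gives 1-methyl-4-({[(1S)-2,6,6-trimethylcyclohex-2-en-1-yl]methyl}sulfonyl)benzene F3. n-BuLi in THF at −78 °C converts this into the α-lithio sulfone F4, which is alkylated by bromide 7 at −78 to −40 °C to give 11; the allylic bromide reacts faster than the acetate.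

Step 7 (amalgam desulfonylation with methanolysis). The risks are incomplete C–S cleavage and base-induced side reactions in the polyene. The fallback sets out from 11 and comes back at 15, with the sulfonyl group removed last under ester-tolerant single-electron conditions. K2CO3 in MeOH gives (2E,6E)-3,7-dimethyl-9-[(4-methylphenyl)sulfonyl]-9-[(1S)-2,6,6-trimethylcyclohex-2-en-1-yl]nona-2,6-dien-1-ol F5. DCC and 4-(dimethylamino)pyridine with acid 14 give the corresponding sulfonyl linoleate F6. SmI2 with HMPA in THF–MeOH at −20 °C then cleaves the sulfone and gives 15 directly.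

Step 3 (SeO2 oxidation). Conversion is typically moderate and over-oxidation to the enal occurs. The fallback sets out from 5 and comes back at 8, so steps 4 and 5 are bypassed as well. Ene-type chlorination of 5 with Ca(OCl)2 and CO2 in CH2Cl2–H2O at 0 °C gives racemic (2E)-6-chloro-3,7-dimethylocta-2,7-dien-1-yl acetate F7. Pd(PPh3)4 (3 mol%) and K2CO3 in THF at rt then couple it with ester 4. Zerovalent palladium ionises the allylic chloride much faster than the allylic acetate, and the sulfonyl ester carbanion attacks the unsubstituted terminus of the allyl complex to give 8. The E/Z ratio of the new trisubstituted olefin has to be checked; E is expected to dominate.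

Further compounds
F1 | step 6 | 1-methyl-4-[(2-{[(1R)-2,4,4-trimethylcyclohex-2-en-1-yl]oxy}-2-[(trimethylsilyl)oxy]ethenyl)sulfonyl]benzene (silyl ketene acetal of 4) | Cc1ccc(cc1)S(=O)(=O)C=C(O[Si](C)(C)C)O[C@H]1C(C)=CC(C)(C)CC1
F2 | step 6 | trimethylsilyl 2-[(4-methylphenyl)sulfonyl]-2-[(1S)-2,6,6-trimethylcyclohex-2-en-1-yl]acetate | Cc1ccc(cc1)S(=O)(=O)C(C(=O)O[Si](C)(C)C)[C@@H]1C(C)=CCCC1(C)C
F3 | step 6 | 1-methyl-4-({[(1S)-2,6,6-trimethylcyclohex-2-en-1-yl]methyl}sulfonyl)benzene | Cc1ccc(cc1)S(=O)(=O)C[C@@H]1C(C)=CCCC1(C)C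
F4 | step 6 | α-lithio derivative of F3, lithium [(4-methylphenyl)sulfonyl][(1S)-2,6,6-trimethylcyclohex-2-en-1-yl]methanide | [Li]C([C@@H]1C(C)=CCCC1(C)C)S(=O)(=O)c1ccc(C)cc1
F5 | step 7 | (2E,6E)-3,7-dimethyl-9-[(4-methylphenyl)sulfonyl]-9-[(1S)-2,6,6-trimethylcyclohex-2-en-1-yl]nona-2,6-dien-1-ol | OC/C=C(\C)CC/C=C(\C)CC([C@@H]1C(C)=CCCC1(C)C)S(=O)(=O)c1ccc(C)cc1
F6 | step 7 | (2E,6E)-3,7-dimethyl-9-[(4-methylphenyl)sulfonyl]-9-[(1S)-2,6,6-trimethylcyclohex-2-en-1-yl]nona-2,6-dien-1-yl (9Z,12Z)-octadeca-9,12-dienoate | CCCCC/C=C\C/C=C\CCCCCCCC(=O)OC/C=C(\C)CC/C=C(\C)CC([C@@H]1C(C)=CCCC1(C)C)S(=O)(=O)c1ccc(C)cc1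
F7 | step 3 | (2E)-6-chloro-3,7-dimethylocta-2,7-dien-1-yl acetate (racemic) | CC(=O)OC/C=C(\C)CCC(Cl)C(C)=C
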